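The blue run, charged with 0.90 mM of acid, may already contain the state I am asked about in the amber flask, and the readings can test that.

| setting | amber | blue | flask |
|---|---|---|---|
| substrate | 20 mM | 20 mM | 20 mM |
| acid | 0.60 mM | 0.90 mM | 0.600 mM |
| scavenger | 10 mM | 10 mM | 10.0 mM |
| remark | the very flask that is asked about, followed so far | run made earlier |  |
| time |  |  | 3.0 min |

| run | time / s | substrate / % | target / % |
|---|---|---|---|
| amber | 10.0 | 82.8 | 8.6 |
| amber | 15.0 | 77.9 | 10.8 |
| amber | 25.0 | 63.1 | 19.1 |
| amber | 40.0 | 50.9 | 29.8 |
| amber | 60.0 | 40.7 | 37.9 |
| amber | 80.0 | 34.1 | 43.4 |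
| blue | 10.0 | 75.6 | 15.2 |
| blue | 15.0 | 64.9 | 18.5 |
| blue | 30.0 | 46.2 | 27.9 |
| blue | 50.0 | 33.7 | 42.4 |
| blue | 80.0 | 23.0 | 53.2 |
| blue | 120 | 16.3 | 66.0 |

(standard deviation of a reading: 1 percentage point)

1. part of the substrate that has reacted at 3.0 min
2. pH of the solution at 3.0 min

I begin with the main step by itself: substrate goes to target under constant [acid], a pseudo-first-order decay whose rate constant I take as proportional to [acid]. Amber's first target reading gives 0.00899 s⁻¹, which puts 80.2 % reacted at 3.0 min. On this step a flask's state follows [acid] times time, so I carry one quantity: 120 s is amber's asked time expressed as blue time, that is, a flask's time multiplied by its [acid] and divided by blue's [acid]. This equals the time of blue's last reading.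

Next I add the reservoir. At that blue reading, 17.7 % of the charge is neither substrate nor target, yet it counts as reacted. If it keeps the same clock, blue gives 83.7 % reacted, 3.5 percentage points above the main step by itself.

Last I look for a further step on plain time, which readings of equal blue time can expose. Amber at 15.0 s and blue at 10.0 s are such a pair: substrate 77.9 % against 75.6 %, target 10.8 % against 15.2 %. That target gap of 4.4 points stands against a scatter of 1 point per reading, so I treat it as a warning. Later, amber at 80.0 s (blue time 53.3 s) and blue at 50.0 s agree more closely in substrate, 34.1 % against 33.7 %.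

The forecast, holding that “the acid survives as a catalyst”, gives 83 % and pH 3.22. My reading lies 0.7 points above its conversion, and I take the same pH, with [acid] staying at 0.600 mM.

The amber flask gives 85.1 % reacted and pH 3.22, from these steps:

    substrate + acid → weak acid + acid + target (k = 16.0 L mol⁻¹ s⁻¹)
    weak acid ⇌ conjugate base + acid, settled at all times (K = 1.30 × 10⁻⁷ M)
    substrate → weak acid + target (k = 1.60 × 10⁻⁴ s⁻¹)
    substrate + weak acid ⇌ idle adduct, settled at all times (K = 1500 L mol⁻¹)
    weak acid + scavenger → scavenged by-product (k = 23.0 L mol⁻¹ s⁻¹)

Without the scatter, blue at its last reading stands at 85.1 % reacted, level with the amber flask at 120 s of blue time. Amber left until 50 s has a blue time of 33.3 s, a little past blue's reading at 30.0 s, where substrate read 46.2 %, and that amber flask holds less, 45.1 %.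

Readings and results stem from a simulated flask on assumed constants, and the scatter is random.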